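**Retrosynthetic overview**
1. Euchrenone a17 comes from its 7-O-methoxymethyl ether by mild acid; that ketone comes from the C4 dithiane by alkylative hydrolysis.
2. The protected flavan dithiane is cut at O1–C8a and C8–C1'' to an (S)-fluoroarene carbinol and prenyl bromide. The plan rests on the contiguous C7–C8–C8a triad of ring A: C8a carries the ring C oxygen O1, C8 carries the prenyl group, and the C7 oxygen beside them polarises a C8–C8a aryne so that oxygen enters at C8a and carbon at C8.
3. The carbinol comes from Corey–Bakshi–Shibata reduction of a β-keto dithiane (sets C2), which comes from double thiol addition of propane-1,3-dithiol to an ynone.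
4. The ynone comes from the acetylide of 1-ethynyl-2-fluoro-4-(methoxymethoxy)benzene and 2,2-dimethylchroman-6-carbaldehyde, then oxidation; the alkyne comes from 2-fluoro-4-hydroxybenzaldehyde.
5. Ring order: ring A, ring B and the dimethylpyran ring are bought; ring C is the only ring made, in the aryne step.

Key step: step 7

Remark: flavanone numbering (O1, C2, C3, C4, C4a, C5 to C8, C8a, prenyl C1'') is used for these atoms in every intermediate; the dithiane is assembled by thiol addition to an ynone and not by metalation of a 2-aryl-1,3-dithiane, because the ring hydrogen between fluorine and the acetal oxygen would compete for the base and release the aryne too early.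

**Route**

Step 1
Reactants: 1 2-fluoro-4-hydroxybenzaldehyde
Product: 2 2-fluoro-4-(methoxymethoxy)benzaldehyde
Conditions: MOMCl (1.3 equiv), iPr2NEt (2 equiv), CH2Cl2, 0 °C to rt
Reagents that add atoms: chloromethyl methyl ether (MOMCl), COCCl
Why: O-alkylation of the phenol with an α-chloro ether (Williamson-type etherification) is fast and leaves the aldehyde and the aryl fluoride untouched; the acetal later acts as ortho-director and as the polarising group of the aryne.

Step 2
Reactants: 2 2-fluoro-4-(methoxymethoxy)benzaldehyde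
Product: 3 1-ethynyl-2-fluoro-4-(methoxymethoxy)benzene
Conditions: dimethyl (1-diazo-2-oxopropyl)phosphonate (1.3 equiv), K2CO3 (2 equiv), MeOH, 0 °C to rt
Reagents that add atoms: dimethyl (1-diazo-2-oxopropyl)phosphonate, CC(=O)C(=[N+]=[N-])P(=O)(OC)OC
Why: Seyferth–Gilbert homologation in the Ohira–Bestmann variant converts the non-enolisable aryl aldehyde into the terminal alkyne under carbonate in methanol, which is too mild to displace fluoride or cleave the acetal.

Step 3
Reactants: 3 1-ethynyl-2-fluoro-4-(methoxymethoxy)benzene; 4 2,2-dimethylchroman-6-carbaldehyde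
Product: 6 rac-1-(2,2-dimethylchroman-6-yl)-3-[2-fluoro-4-(methoxymethoxy)phenyl]prop-2-yn-1-ol, via lithium acetylide 5 (not isolated)
Conditions: n-BuLi (1.0 equiv), THF, −78 °C; then 4, −78 to 0 °C; aq NH4Cl
Reagents that add atoms: none
Why: The acetylenic hydrogen is far more acidic than any ring hydrogen, so one equivalent of base at −78 °C should give only the acetylide, which adds 1,2 to the aldehyde (carbonyl alkynylation); the carbinol centre is racemic and is erased in step 4.

Step 4
Reactants: 6 rac-1-(2,2-dimethylchroman-6-yl)-3-[2-fluoro-4-(methoxymethoxy)phenyl]prop-2-yn-1-ol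
Product: 7 1-(2,2-dimethylchroman-6-yl)-3-[2-fluoro-4-(methoxymethoxy)phenyl]prop-2-yn-1-one
Conditions: activated MnO2 (excess), CH2Cl2, rt
Reagents that add atoms: none
Why: MnO2 oxidation of a benzylic and propargylic alcohol to the ynone is selective and neutral, so the ethers and the acid-sensitive carbinol are not exposed to acid.

Step 5
Reactants: 7 1-(2,2-dimethylchroman-6-yl)-3-[2-fluoro-4-(methoxymethoxy)phenyl]prop-2-yn-1-one; 8 propane-1,3-dithiol
Product: 10 1-(2,2-dimethylchroman-6-yl)-2-{2-[2-fluoro-4-(methoxymethoxy)phenyl]-1,3-dithian-2-yl}ethan-1-one, via β-sulfanyl enone 9 (not isolated)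
Conditions: 8 (1.1 equiv), NaOMe (1.2 equiv), MeOH/CH2Cl2 (4:1), −10 °C to rt
Reagents that add atoms: none
Why: Double conjugate (thia-Michael) addition: the first thiolate adds at the β-carbon to give vinyl sulfide 9 and the pendant thiol then closes the six-membered dithiane on the same carbon, so C4 is masked without acid and without metalating the fluoroarene.

Step 6
Reactants: 10 1-(2,2-dimethylchroman-6-yl)-2-{2-[2-fluoro-4-(methoxymethoxy)phenyl]-1,3-dithian-2-yl}ethan-1-one
Product: 11 (S)-1-(2,2-dimethylchroman-6-yl)-2-{2-[2-fluoro-4-(methoxymethoxy)phenyl]-1,3-dithian-2-yl}ethan-1-ol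
Conditions: (R)-Me-CBS oxazaborolidine [(R)-1-methyl-3,3-diphenyltetrahydro-1H,3H-pyrrolo[1,2-c][1,3,2]oxazaborole] (0.2 equiv), BH3·SMe2 (1.0 equiv), THF, −20 °C; MeOH quench, aqueous work-up
Reagents that add atoms: none
Why: Corey–Bakshi–Shibata reduction, in which the ketone binds the catalyst boron with the aryl group as the large and the CH2 arm as the small substituent, so the (R)-catalyst should deliver hydride to the Re face and set C2 as S.

Step 7
Reactants: 11 (S)-1-(2,2-dimethylchroman-6-yl)-2-{2-[2-fluoro-4-(methoxymethoxy)phenyl]-1,3-dithian-2-yl}ethan-1-ol; 12 prenyl bromide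
Product: 17 (2S)-2-(2,2-dimethylchroman-6-yl)-7-(methoxymethoxy)-8-(3-methylbut-2-en-1-yl)spiro[chromane-4,2'-[1,3]dithiane], via C8-lithio fluoroarene alkoxide 13 (not isolated), via aryne alkoxide 14 (not isolated), via C8-lithio flavan 15 (not isolated), via C8 arylcopper 16 (not isolated)
Conditions: n-BuLi (2.05 equiv, titrated), THF (0.02 M), −78 °C, 1 h; warm slowly to −25 °C; recool to −78 °C, CuBr·SMe2 (1.1 equiv), −78 to −40 °C; 12 (1.5 equiv), −40 to 0 °C; aq NH4Cl
Reagents that add atoms: none
Why: Proposed new method: two equivalents of butyllithium are consumed at −78 °C, one by the hydroxyl group and one by H8, which is flanked by fluorine and the methoxymethoxy group and is therefore the preferred site of ring metalation (13); above about −40 °C 13 ejects LiF and the C8–C8a aryne 14 appears with its alkoxide already in place. The alkoxide adds in the ring plane to C8a, closing ring C in a 6-exo-dig manner (O1–C8a) and leaving aryllithium 15 at C8, which is passed to copper (16) and substitutes prenyl bromide at its primary carbon (C8–C1''). The closest known reaction types are ring closures of tethered alkoxide, amide and carbanion nucleophiles onto arynes released from 2-fluoroaryllithiums with electrophilic quench of the aryllithium so formed, and the copper-mediated prenylation of aryllithiums flanked by two ether oxygens. No stereocentre is created; because ring C is closed at the aromatic carbon and the benzylic C2–O bond stays intact, the S centre from step 6 cannot ionise or invert, an advantage over any closure that would make O1–C2. Regioselectivity across the aryne is required and is doubly assured: a three-atom tether from C4a can span only to C8a, and a 3-alkoxyaryne is attacked at the carbon remote from oxygen, so the carbanion develops at C8 beside the inductively withdrawing C7–O bond, where O1 and the acetal oxygen chelate it. Chemoselectivity against intermolecular carbanion addition to the aryne is also required and should follow from the exact charge of base (no alkyllithium left when the aryne forms), high dilution and the hindered nature of the aryllithiums present.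

Step 8
Reactants: 17 (2S)-2-(2,2-dimethylchroman-6-yl)-7-(methoxymethoxy)-8-(3-methylbut-2-en-1-yl)spiro[chromane-4,2'-[1,3]dithiane]
Product: 18 (2S)-2-(2,2-dimethylchroman-6-yl)-7-(methoxymethoxy)-8-(3-methylbut-2-en-1-yl)chroman-4-one
Conditions: MeI (10 equiv), CaCO3 (5 equiv), MeCN/H2O (9:1), 45 °C
Reagents that add atoms: water, O
Why: Alkylative dithiane hydrolysis: S-methylation gives a sulfonium ion that opens to a thionium ion stabilised by O1 and the para acetal oxygen and is then hydrolysed, while the buffered neutral medium should spare the prenyl alkene, the acetal and C2 (no base for retro-oxa-Michael ring opening).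

Step 9
Reactants: 18 (2S)-2-(2,2-dimethylchroman-6-yl)-7-(methoxymethoxy)-8-(3-methylbut-2-en-1-yl)chroman-4-one
Product: 19 euchrenone a17, (2S)-2-(2,2-dimethylchroman-6-yl)-7-hydroxy-8-(3-methylbut-2-en-1-yl)chroman-4-one
Conditions: HCl (3 M aq.), MeOH, 40 °C
Reagents that add atoms: none
Why: Acid-catalysed acetal exchange with methanol removes the methoxymethyl group from the C7 phenol under conditions mild enough that cyclisation of the ortho-prenyl phenol to a chroman and ionisation at C2 should not compete.

**Compound list**
1 | 2-fluoro-4-hydroxybenzaldehyde | O=Cc1ccc(O)cc1F | starting material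
2 | 2-fluoro-4-(methoxymethoxy)benzaldehyde | O=Cc1ccc(OCOC)cc1F | intermediate
3 | 1-ethynyl-2-fluoro-4-(methoxymethoxy)benzene | C#Cc1ccc(OCOC)cc1F | intermediate
4 | 2,2-dimethylchroman-6-carbaldehyde | O=Cc1ccc2c(c1)CCC(C)(C)O2 | starting material
5 | lithium [2-fluoro-4-(methoxymethoxy)phenyl]acetylide | [Li]C#Cc1ccc(OCOC)cc1F | intermediate
6 | rac-1-(2,2-dimethylchroman-6-yl)-3-[2-fluoro-4-(methoxymethoxy)phenyl]prop-2-yn-1-ol | OC(C#Cc1ccc(OCOC)cc1F)c1ccc2c(c1)CCC(C)(C)O2 | intermediate
7 | 1-(2,2-dimethylchroman-6-yl)-3-[2-fluoro-4-(methoxymethoxy)phenyl]prop-2-yn-1-one | O=C(C#Cc1ccc(OCOC)cc1F)c1ccc2c(c1)CCC(C)(C)O2 | intermediate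
8 | propane-1,3-dithiol | SCCCS | starting material
9 | 1-(2,2-dimethylchroman-6-yl)-3-[2-fluoro-4-(methoxymethoxy)phenyl]-3-[(3-sulfanylpropyl)sulfanyl]prop-2-en-1-one (alkene geometry not defined) | O=C(C=C(SCCCS)c1ccc(OCOC)cc1F)c1ccc2c(c1)CCC(C)(C)O2 | intermediate
10 | 1-(2,2-dimethylchroman-6-yl)-2-{2-[2-fluoro-4-(methoxymethoxy)phenyl]-1,3-dithian-2-yl}ethan-1-one | O=C(CC1(SCCCS1)c1ccc(OCOC)cc1F)c1ccc2c(c1)CCC(C)(C)O2 | intermediate
11 | (S)-1-(2,2-dimethylchroman-6-yl)-2-{2-[2-fluoro-4-(methoxymethoxy)phenyl]-1,3-dithian-2-yl}ethan-1-ol | O[C@H](c1ccc2c(c1)CCC(C)(C)O2)CC1(SCCCS1)c1ccc(OCOC)cc1F | intermediate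
12 | prenyl bromide (1-bromo-3-methylbut-2-ene) | CC(C)=CCBr | starting material
13 | lithium alkoxide of 11 lithiated at C8 (between F and the acetal oxygen) | [Li]O[C@H](c1ccc2c(c1)CCC(C)(C)O2)CC1(SCCCS1)c1ccc(OCOC)c([Li])c1F | intermediate
14 | lithium alkoxide carrying the C8–C8a aryne | [Li]O[C@H](c1ccc2c(c1)CCC(C)(C)O2)CC1(SCCCS1)C1=CC=C(OCOC)C#C1 | intermediate
15 | (2S)-8-lithio-7-(methoxymethoxy)-2-(2,2-dimethylchroman-6-yl)spiro[chromane-4,2'-[1,3]dithiane] | [Li]c1c(OCOC)ccc2c1O[C@H](c1ccc3c(c1)CCC(C)(C)O3)CC21SCCCS1 | intermediate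
16 | C8 arylcopper derived from 15 | [Cu]c1c(OCOC)ccc2c1O[C@H](c1ccc3c(c1)CCC(C)(C)O3)CC21SCCCS1 | intermediate
17 | (2S)-2-(2,2-dimethylchroman-6-yl)-7-(methoxymethoxy)-8-(3-methylbut-2-en-1-yl)spiro[chromane-4,2'-[1,3]dithiane] | CC(C)=CCc1c(OCOC)ccc2c1O[C@H](c1ccc3c(c1)CCC(C)(C)O3)CC21SCCCS1 | intermediate
18 | (2S)-2-(2,2-dimethylchroman-6-yl)-7-(methoxymethoxy)-8-(3-methylbut-2-en-1-yl)chroman-4-one | CC(C)=CCc1c(OCOC)ccc2c1O[C@H](c1ccc3c(c1)CCC(C)(C)O3)CC2=O | intermediate
19 | euchrenone a17 | CC(C)=CCc1c(O)ccc2c1O[C@H](c1ccc3c(c1)CCC(C)(C)O3)CC2=O | target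

**Step count**
Total: 9 steps. Longest linear sequence: 9 steps (1 to 19); compounds 4, 8 and 12 enter as bought materials.

**Steps most likely to fail**

Step 7 (proposed method). The aryne may be intercepted by an organolithium other than the tethered alkoxide (residual butyllithium or a second aryllithium), or the C8 carbanion may be protonated before it reaches copper. Fallback by known chemistry, making the two bonds one after the other: from 11, the potassium alkoxide (KOtBu, DMF, 90 °C) displaces fluoride in an intramolecular nucleophilic aromatic substitution to give (2S)-2-(2,2-dimethylchroman-6-yl)-7-(methoxymethoxy)spiro[chromane-4,2'-[1,3]dithiane] F1. Directed ortho-lithiation of this compound between O1 and the acetal oxygen (n-BuLi, THF, 0 °C), then CuBr·SMe2 and prenyl bromide 12, should give 17, where the route is rejoined.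

Step 6. Facial discrimination may be poor because the dithianylmethyl arm is nearly as bulky as the aryl group. Fallback by resolution: from 10, NaBH4 (MeOH/THF, 0 °C) gives the racemic carbinol rac-1-(2,2-dimethylchroman-6-yl)-2-{2-[2-fluoro-4-(methoxymethoxy)phenyl]-1,3-dithian-2-yl}ethan-1-ol F2, which is acylated with (1S)-camphanic chloride (Et3N, DMAP, CH2Cl2). The diastereomeric esters are separated by chromatography or crystallisation, and the (1S)-camphanate of the S alcohol F3 is methanolysed (K2CO3, MeOH) to 11.

Step 8. S-Alkylation at the fully substituted dithiane may be slow, and prolonged heating may erode C2 by ring opening and reclosure. Fallback by oxidative instead of alkylative activation: from 17, NaIO4 (MeOH/THF/H2O, 0 °C), which leaves the prenyl alkene alone, gives the dithiane monosulfoxide of 17 F4 (mixture at sulfur). Dilute HCl in MeOH/THF (40 °C) then hydrolyses the S-oxide thioacetal and cleaves the methoxymethyl ether in the same flask, so the route is rejoined at 19.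

**Further compounds**
F1 | step 7 | (2S)-2-(2,2-dimethylchroman-6-yl)-7-(methoxymethoxy)spiro[chromane-4,2'-[1,3]dithiane] | COCOc1ccc2c(c1)O[C@H](c1ccc3c(c1)CCC(C)(C)O3)CC21SCCCS1
F2 | step 6 | rac-1-(2,2-dimethylchroman-6-yl)-2-{2-[2-fluoro-4-(methoxymethoxy)phenyl]-1,3-dithian-2-yl}ethan-1-ol | OC(c1ccc2c(c1)CCC(C)(C)O2)CC1(SCCCS1)c1ccc(OCOC)cc1F
F3 | step 6 | (1S)-camphanate of the (S)-carbinol 11 | O=C(O[C@H](c1ccc2c(c1)CCC(C)(C)O2)CC1(SCCCS1)c1ccc(OCOC)cc1F)[C@@]12CC[C@@](C)(C(=O)O1)C2(C)C
F4 | step 8 | dithiane monosulfoxide of 17 (mixture at sulfur) | CC(C)=CCc1c(OCOC)ccc2c1O[C@H](c1ccc3c(c1)CCC(C)(C)O3)CC21SCCCS1=O
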